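# Proposed synthesis of CNP0265841.0 (14) by growing both benzene rings on dimethyl glutarate

## The problem

Compound 14 is an unsymmetrical methylenebis(acylphloroglucinol): two hexasubstituted benzene rings joined only through one CH2 group, with no stereocentre. Numbering follows the SMILES string. Ring A has OCH3 at C1, CH3 at C2, OH at C3, the bridge at C4, OH at C5 and 3-methylbutanoyl at C6; ring B has the same pattern at C1' to C6', with 2-methylpropanoyl at C6'. The halves differ by one CH2 group far from the bridge, so two monomers are equal nucleophiles at C4 and C4'. Any union through a one-carbon electrophile therefore gives both homodimers beside 14, each only one CH2 away from it.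

The methyl ether sits at C1, on the oxygen that is chelated to the ketone and flanked by the C-methyl group. The more acidic para hydroxyl (C3) and the second chelated hydroxyl (C5) are free, which is the reverse of what methylation of a triol delivers. The ArCH2Ar link between two phloroglucinol rings is cleaved reversibly by hot alkali or strong acid (rottlerone change), which would scramble the halves, and strong Lewis acids strip methyl ethers ortho to ketones, so the last steps must be mild.

The feature that opens the structure is this. C5, C4, the bridge carbon, C4' and C5' form an unbranched five-carbon chain oxygenated at both ends, that is a pentanedioate. The rest of each ring with its ketone, C3–C2(CH3)–C1(OCH3)–C6–C(=O)R, is atom for atom C2–C3–C4–C5–C6 of a 6-alkyl-4-methoxy-3-methyl-2-pyrone, a ring with only one hydroxyl to methylate.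

## Retrosynthesis

**Idea of the plan.** Neither aryl–CH2 bond is ever made. The bridge is C3 of diester 10, and each benzene ring is grown on one ester terminus of 10 from a pyrone.

**Disconnection 1, ring A, bonds C3–C4 and C5–C6 (14 ⇒ 13 ⇒ 12 + 9).**
- The neighbouring cut, C4–CH2, leads back to two look-alike arenes and to statistical coupling. A cut inside ring A leaves the bridge carbon on ring B throughout.
- Opening C5–C6, the bond that the biosynthesis closes, gives keto ester 13. There C6 is a CH2 activated by the ketone on one side and, through the C1=C2 enol ether, by the C3 ketone on the other; C5 is a methyl ester.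
- Cutting C3–C4 of 13 separates the ester enolate of propanoate 12 from an acyl donor whose enol lactone is pyrone 9.
- 12 has one ring fewer than 14, and 9 is a small heterocycle that already carries CH3, OCH3 and the ketone carbon in their final order.
- The forward reaction must add the enolate to the lactone carbonyl of 9, not to its C4 or C6, and must then fold in the Claisen mode, not the aldol mode.

**Disconnection 2, ring B, bonds C3'–C4' and C5'–C6' (12 ⇒ 11 ⇒ 10 + 5).**
- The same cut in ring B leaves diester 10. Its C3 is the bridge, its C2 and C4 are C4' and C4, and its C1 and C5 are C5' and C5.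
- The two termini of 10 are used one after the other in separate flasks, so pyrones 5 and 9 never compete and cross-selectivity follows from the order of addition.
- Ring B comes first for two reasons. Pyrone 5 has only a methine in its side chain, the least acidic lateral position. The 2-methylpropanoyl ketone of 12 offers no CH2 to the strong base of the second annulation.
- The forward reaction must use only one end of a symmetrical diester, which an excess of 10 secures.

**Disconnection 3, the O–CH3 bonds (9 ⇒ 8, 5 ⇒ 4).**
- In 8 and 4 the future C1 oxygen is the only hydroxyl. The future C3 oxygen is the lactone carbonyl oxygen, the future ketone oxygen is the ring oxygen, and the C5 oxygen is still in 10 or 12.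
- The hardest regiochemical question of the arene series is thus reduced to the O-methylation of a monohydroxy compound.

**Disconnection 4, the lactone C–O bonds (8 ⇒ 7, 4 ⇒ 3).** Each pyrone is the enol lactone of a 3,5-dioxo ester, so the forward step is a simple cyclisation with one possible six-membered outcome.

**Disconnection 5, the bonds between C6 or C6' and the ketone carbons (7 ⇒ 1 + 6, 3 ⇒ 1 + 2).**
- The terminal carbon of keto ester 1 becomes C6 or C6', and esters 6 and 2 deliver the two acyl groups.
- One common building block serves both halves. All 24 skeletal carbons come from four commodity esters (1 used twice, 2, 6, 10), and the two O-methyl carbons come from the methylating agent.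

## Roads not taken

**Alternative 1:** cut both aryl–CH2 bonds (the obvious route).
- The forward key step joins monomers A1 and A2 with formaldehyde A3. In the directed form, A2 is converted to Mannich base A4, which on heating releases quinone methide A5 for capture by A1.
- A1 and A2 are equally nucleophilic at the open position, so the direct version is statistical.
- The directed version relies on an o-hydroxybenzyl leaving group that the product also contains. The product can therefore re-ionise and exchange halves under the same conditions.
- Each monomer also needs its own protecting-group sequence to put the methyl ether on the least reactive of three hydroxyls.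
- The chosen plan removes both the selectivity problem and all protecting groups.

**Alternative 2:** cut C4–C5 and C4'–C5' and take 14 as an isomer of bis-pyrone A6, in which a C5 diacid supplies C3–C4–CH2–C4'–C3'. The forward key step is a double alkoxide-induced opening and Dieckmann re-closure.
- The closing carbanion would be C4, a CH2 activated by one ketone only. The opened chain holds a far more acidic C2–H, so forcing base would be needed at the very stage where the bridge can scramble.
- The C6 ketone competes with the ester as acceptor, leading to aldol closure.
- A6 must be built linearly, one pyrone and one C-acylation after the other.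
- The chosen plan closes the ring from the doubly activated C6 under mild methoxide and is convergent.

**Alternative 3:** cut C2–C3 and C5–C6 in both rings. The forward key step is a double [3+3] Claisen condensation of tetraester A7 with the dianions of diketones A8 and A9, giving hexaphenol A10.
- The tetraester brings seven carbons at once.
- Its two malonate ends are identical, so the two diketones are again distributed statistically.
- A10 would then need methylation of just two of six hydroxyls, both chelated and hindered, which structure and acidity do not support.

Key step: step 8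

Assumption: 14 is treated as the tetraphenol tautomer drawn in the SMILES string. The stereocentres of 1, 3, 7, 11 and 13 lie between carbonyl groups, are racemic and labile, and vanish on lactonisation or aromatisation.

## Route

Step 1
Reactants: 1 methyl 2-methyl-3-oxobutanoate; 2 methyl 2-methylpropanoate
Product: 3 methyl 2,6-dimethyl-3,5-dioxoheptanoate
Conditions: 1 (2 equiv), LiN(iPr)2 (4 equiv), THF, −78 to 0 °C; then 2 (1 equiv), 0 °C to rt; 1 M HCl
Reagents that add atoms: none
Why: Crossed Claisen condensation at the gamma carbon of a beta-keto ester dianion: of the two carbanion sites of doubly deprotonated 1 the terminal CH2 is the more reactive and attacks ester 2, which sets the bond between the future C6' and the ketone carbon. The second equivalent of dianion absorbs the acidic proton of the 1,3-diketone that is formed and returns to 1 on work-up.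

Step 2
Reactants: 3 methyl 2,6-dimethyl-3,5-dioxoheptanoate
Product: 4 4-hydroxy-3-methyl-6-(propan-2-yl)-2H-pyran-2-one
Conditions: DBU (1.5 equiv), toluene, 80 °C; 1 M HCl
Reagents that add atoms: none
Why: Enol lactonisation of a 3,5-dioxo ester, the standard entry to 4-hydroxy-2-pyrones: the enolate oxygen at C5 attacks the ester (6-exo-trig), methanol leaves and the stabilised pyrone anion is the sink.

Step 3
Reactants: 4 4-hydroxy-3-methyl-6-(propan-2-yl)-2H-pyran-2-one
Product: 5 4-methoxy-3-methyl-6-(propan-2-yl)-2H-pyran-2-one
Conditions: Me2SO4, K2CO3, acetone, reflux
Reagents that add atoms: dimethyl sulfate COS(=O)(=O)OC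
Why: Williamson-type O-methylation of a vinylogous carboxylic acid; 4 holds a single hydroxyl, so the methyl ether of ring B is placed next to the C-methyl group without any choice among phenols. K2CO3 in acetone with the sulfate is the usual combination for alkylation at the C4 oxygen of 4-hydroxy-2-pyrones.

Step 4
Reactants: 1 methyl 2-methyl-3-oxobutanoate; 6 methyl 3-methylbutanoate
Product: 7 methyl 2,7-dimethyl-3,5-dioxooctanoate
Conditions: 1 (2 equiv), LiN(iPr)2 (4 equiv), THF, −78 to 0 °C; then 6 (1 equiv), 0 °C to rt; 1 M HCl
Reagents that add atoms: none
Why: Same crossed Claisen condensation of the beta-keto ester dianion as in step 1, here with the less hindered ester 6; it sets the bond between the future C6 and the 3-methylbutanoyl carbonyl carbon.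

Step 5
Reactants: 7 methyl 2,7-dimethyl-3,5-dioxooctanoate
Product: 8 4-hydroxy-3-methyl-6-(2-methylpropyl)-2H-pyran-2-one
Conditions: DBU (1.5 equiv), toluene, 80 °C; 1 M HCl
Reagents that add atoms: none
Why: Enol lactonisation of the 3,5-dioxo ester as in step 2 (6-exo-trig attack of the C5 enolate oxygen on the ester, loss of methanol).

Step 6
Reactants: 8 4-hydroxy-3-methyl-6-(2-methylpropyl)-2H-pyran-2-one
Product: 9 4-methoxy-3-methyl-6-(2-methylpropyl)-2H-pyran-2-one
Conditions: Me2SO4, K2CO3, acetone, reflux
Reagents that add atoms: dimethyl sulfate COS(=O)(=O)OC
Why: Williamson-type O-methylation of the only hydroxyl of 8, as in step 3; it fixes the methyl ether of ring A at the future C1.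

Step 7
Reactants: 5 4-methoxy-3-methyl-6-(propan-2-yl)-2H-pyran-2-one; 10 dimethyl pentanedioate
Product: 12 methyl 3-[2,6-dihydroxy-4-methoxy-3-methyl-5-(2-methylpropanoyl)phenyl]propanoate, via acylglutarate 11 (not isolated)
Conditions: 10 (3 equiv), LiN(iPr)2 (2.1 equiv), THF, −78 °C; 5 (1 equiv), −78 to 0 °C; then Mg(OMe)2, MeOH, 40 °C; 1 M HCl
Reagents that add atoms: none
Why: Proposed new method: the lithium mono-enolate of 10 should add to the lactone carbonyl C2 of 5 (crossed Claisen condensation on an enol lactone), the ring oxygen leaving as the enolate of the isopropyl ketone to give 11; in 11 the CH2 flanked by that ketone and the methyl enol ether is doubly activated and held cis to the new keto ester by the former C3=C4 bond, so that under Mg(OMe)2 it closes on the ester carbonyl (6-(enolexo)-exo-trig Claisen condensation), loses methanol and enolises to ring B. The closest known reaction types are the attack of o-toluate carbanions on C2 of 4-methoxy-2-pyrones followed by Claisen ring closure, and the Mg(OMe)2-induced Claisen folding of 3,5,7-trioxo esters to acylphloroglucinols. An excess of 10 keeps the second ester terminus untouched, and every other carbanion–carbonyl pair in 11 would give a four- or eight-membered ring or a quaternary aldol that cannot aromatise.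

Step 8
Reactants: 12 methyl 3-[2,6-dihydroxy-4-methoxy-3-methyl-5-(2-methylpropanoyl)phenyl]propanoate; 9 4-methoxy-3-methyl-6-(2-methylpropyl)-2H-pyran-2-one
Product: 14 1-[3-({2,6-dihydroxy-4-methoxy-3-methyl-5-(2-methylpropanoyl)phenyl}methyl)-2,4-dihydroxy-6-methoxy-5-methylphenyl]-3-methylbutan-1-one (CNP0265841.0), via keto ester 13 (not isolated)
Conditions: 12, LiN(iPr)2 (3.2 equiv), THF/DMPU, −78 °C; 9 (1.2 equiv), −78 to 0 °C; then Mg(OMe)2, MeOH, 25–40 °C; cold 1 M HCl
Reagents that add atoms: none
Why: Proposed new method: three equivalents of LiN(iPr)2 convert 12 into its bis-phenoxide ester enolate; the two phenoxides turn the aryl ketone of ring B into a vinylogous carboxylate that is neither enolised nor attacked, so the CH2 next to the ester (the future C4) is the only carbanion. It adds to the lactone carbonyl C2 of 9 (crossed Claisen condensation on an enol lactone), the C2–O1 bond breaks and the ring oxygen leaves as the enolate of the isobutyl ketone, which gives 13 with the C3–C4 bond in place. In 13 the CH2 between that ketone and the methyl enol ether (old pyrone C5, future C6) is doubly activated and is kept cis to the keto ester by the old C3=C4 double bond, so under equilibrating Mg(OMe)2/MeOH it attacks the ester carbonyl (future C5) in a 6-(enolexo)-exo-trig Claisen condensation, the same bond that the biosynthesis closes, and loss of methoxide with two enolisations gives ring A. The closest known reaction types are the addition of o-toluate carbanions to C2 of 4-methoxy-2-pyrones followed by Claisen closure to naphthols, the acylation of ester enolates by lactones, and the Mg(OMe)2-induced Claisen folding of 3,5,7-trioxo esters and their pyrones to acylphloroglucinols. Site selectivity at the pyrone (C2 against C4 and C6) rests on the hard lithium enolate at low temperature, on the donor-deactivated C4 and on the alkyl-shielded C6; proton transfer from the side-chain CH2 of 9 is reversible and harmless, while addition is drained by the irreversible aromatisation. Folding selectivity is secured by the chain itself: all other carbanion–carbonyl pairs of 13 would give four- or eight-membered rings or a quaternary aldol that cannot aromatise and reverts, and lactonisation of the ester onto a ring B phenoxide only makes it a better acceptor. The substitution pattern is not a matter of selectivity, since CH3, OCH3 and the ketone carbon travel from 9 in their final order and the cross-selectivity is fixed by the chain of 12; methoxide is the only alkoxide present, so exchange at ester or enol ether is degenerate. No stereocentre is formed, and the one in 13 disappears on aromatisation.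

## Compound list

1 | methyl 2-methyl-3-oxobutanoate (racemic) | COC(=O)C(C)C(C)=O | starting material
2 | methyl 2-methylpropanoate | COC(=O)C(C)C | starting material
3 | methyl 2,6-dimethyl-3,5-dioxoheptanoate (racemic) | COC(=O)C(C)C(=O)CC(=O)C(C)C | intermediate
4 | 4-hydroxy-3-methyl-6-(propan-2-yl)-2H-pyran-2-one | CC(C)C1=CC(O)=C(C)C(=O)O1 | intermediate
5 | 4-methoxy-3-methyl-6-(propan-2-yl)-2H-pyran-2-one | COC1=C(C)C(=O)OC(C(C)C)=C1 | intermediate
6 | methyl 3-methylbutanoate | COC(=O)CC(C)C | starting material
7 | methyl 2,7-dimethyl-3,5-dioxooctanoate (racemic) | COC(=O)C(C)C(=O)CC(=O)CC(C)C | intermediate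
8 | 4-hydroxy-3-methyl-6-(2-methylpropyl)-2H-pyran-2-one | CC(C)CC1=CC(O)=C(C)C(=O)O1 | intermediate
9 | 4-methoxy-3-methyl-6-(2-methylpropyl)-2H-pyran-2-one | COC1=C(C)C(=O)OC(CC(C)C)=C1 | intermediate
10 | dimethyl pentanedioate (dimethyl glutarate) | COC(=O)CCCC(=O)OC | starting material
11 | dimethyl 2-[(2E)-3-methoxy-2,6-dimethyl-5-oxohept-2-enoyl]pentanedioate (racemic, not isolated) | COC(=O)CCC(C(=O)OC)C(=O)/C(C)=C(OC)\CC(=O)C(C)C | intermediate
12 | methyl 3-[2,6-dihydroxy-4-methoxy-3-methyl-5-(2-methylpropanoyl)phenyl]propanoate | COC(=O)CCc1c(O)c(C)c(OC)c(C(=O)C(C)C)c1O | intermediate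
13 | methyl (4E)-2-{[2,6-dihydroxy-4-methoxy-3-methyl-5-(2-methylpropanoyl)phenyl]methyl}-5-methoxy-4,9-dimethyl-3,7-dioxodec-4-enoate (racemic, not isolated) | COC(=O)C(Cc1c(O)c(C)c(OC)c(C(=O)C(C)C)c1O)C(=O)/C(C)=C(OC)\CC(=O)CC(C)C | intermediate
14 | 1-[3-({2,6-dihydroxy-4-methoxy-3-methyl-5-(2-methylpropanoyl)phenyl}methyl)-2,4-dihydroxy-6-methoxy-5-methylphenyl]-3-methylbutan-1-one | COc1c(C)c(O)c(Cc2c(O)c(C)c(OC)c(C(=O)C(C)C)c2O)c(O)c1C(=O)CC(C)C | target

## Step count and least certain steps

Total step count: 8. Longest linear sequence: 5 (steps 1, 2, 3, 7, 8). The branch of steps 4 to 6 joins at step 8. No protecting group is used.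

**Step 8 (key step, Proposed new method).**
- Most likely failures:
  - proton transfer from the side-chain CH2 of the pyrone to the ester enolate in place of addition;
  - poor solubility and aggregation of the trianion;
  - conjugate attack at C4 or C6 of the pyrone;
  - exchange of the two halves by reversible cleavage of the bridge if the methoxide stage is run too hot or too long.
- Fallback with known chemistry, from 12 back to 14. The ester carbon of 12 is made C3 instead of C5 of ring A, and the ketone is put on last.
- The bis-phenoxide of 12 acylates the dianion of methyl 3-oxopentanoate at its gamma carbon to give the 3,5-dioxo ester F1, and DBU closes it to the 4-hydroxy-2-pyrone F2.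
- The pyrone hydroxyl, by far the most acidic one, is methylated alone (one equivalent each of KHCO3 and dimethyl sulfate) to the 4-methoxy-2-pyrone F3.
- Mg(OMe)2 in methanol opens F3 to the methoxy keto ester F4. NaOMe closes F4 by Dieckmann condensation from the CH2 next to the ketone to the deacyl diarylmethane F5.
- F5 has one free ring position, C6, and Friedel–Crafts acylation there with 3-methylbutanoic acid and BF3·OEt2 gives 14.

**Step 7 (Proposed new method).**
- Most likely failures:
  - reaction at both ends of the diester or self-condensation of its enolate;
  - proton transfer to the enolate from the pyrone side chain;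
  - lactonisation of the propanoate arm onto a neighbouring phenol during acidic work-up.
- Fallback with known chemistry, from 5 back to 11.
- Mg(OMe)2 in methanol opens 5 to the keto ester F6, a known reaction of 4-methoxy-2-pyrones.
- tert-Butyldimethylsilyl triflate and Et3N mask the only acidic CH2 of F6 as the silyl dienol ether F7.
- F7 has no acidic proton and serves as the non-enolisable partner in an ordinary crossed Claisen condensation with the lithium enolate of 10, giving the masked acylglutarate F8.
- Bu4NF sets free 11, which is folded with Mg(OMe)2 as in step 7.

**Step 1.**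
- Most likely failures: slow attack of the dianion on the branched ester, quenching of the dianion by the more acidic product, and self-condensation of the keto ester on warming.
- Fallback from 1 back to 3.
- Two equivalents of trimethylsilyl triflate with Et3N turn 1 into the bis(silyl enol ether) F9, a neutral equivalent of the dianion.
- The terminal carbon of F9 is acylated by 2-methylpropanoyl chloride in CH2Cl2 at low temperature (Mukaiyama-type acylation), and aqueous work-up gives 3.

**Step 3.**
- Most likely failure: alkylation of the ambident pyrone anion at the carbonyl oxygen in place of the C4 oxygen, favoured by the flanking C3 methyl group.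
- Fallback from 4 back to 5, in which the C4–O bond is made from the other side.
- POCl3 converts 4 into the 4-chloro-2-pyrone F10, and NaOMe in methanol replaces chloride by addition–elimination at C4, where no ambident anion is involved.

## Further compounds

F1 | step 8 | methyl 7-[2,6-dihydroxy-4-methoxy-3-methyl-5-(2-methylpropanoyl)phenyl]-4-methyl-3,5-dioxoheptanoate | COC(=O)CC(=O)C(C)C(=O)CCc1c(O)c(C)c(OC)c(C(=O)C(C)C)c1O
F2 | step 8 | 6-{2-[2,6-dihydroxy-4-methoxy-3-methyl-5-(2-methylpropanoyl)phenyl]ethyl}-4-hydroxy-5-methyl-2H-pyran-2-one | CC1=C(CCc2c(O)c(C)c(OC)c(C(=O)C(C)C)c2O)OC(=O)C=C1O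
F3 | step 8 | 6-{2-[2,6-dihydroxy-4-methoxy-3-methyl-5-(2-methylpropanoyl)phenyl]ethyl}-4-methoxy-5-methyl-2H-pyran-2-one | CC1=C(CCc2c(O)c(C)c(OC)c(C(=O)C(C)C)c2O)OC(=O)C=C1OC
F4 | step 8 | methyl (2E)-7-[2,6-dihydroxy-4-methoxy-3-methyl-5-(2-methylpropanoyl)phenyl]-3-methoxy-4-methyl-5-oxohept-2-enoate | COC(=O)/C=C(OC)\C(C)C(=O)CCc1c(O)c(C)c(OC)c(C(=O)C(C)C)c1O
F5 | step 8 | 1-{3-[(2,6-dihydroxy-4-methoxy-3-methylphenyl)methyl]-2,4-dihydroxy-6-methoxy-5-methylphenyl}-2-methylpropan-1-one | COc1cc(O)c(Cc2c(O)c(C)c(OC)c(C(=O)C(C)C)c2O)c(O)c1C
F6 | step 7 | methyl (2E)-3-methoxy-2,6-dimethyl-5-oxohept-2-enoate | COC(=O)/C(C)=C(OC)\CC(=O)C(C)C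
F7 | step 7 | methyl (2E,4Z)-5-[(tert-butyldimethylsilyl)oxy]-3-methoxy-2,6-dimethylhepta-2,4-dienoate | COC(=O)/C(C)=C(OC)\C=C(/O[Si](C)(C)C(C)(C)C)C(C)C
F8 | step 7 | dimethyl 2-{(2E,4Z)-5-[(tert-butyldimethylsilyl)oxy]-3-methoxy-2,6-dimethylhepta-2,4-dienoyl}pentanedioate | COC(=O)CCC(C(=O)OC)C(=O)/C(C)=C(OC)\C=C(/O[Si](C)(C)C(C)(C)C)C(C)C
F9 | step 1 | 1-methoxy-2-methyl-1,3-bis(trimethylsilyloxy)buta-1,3-diene (mixture of double-bond isomers) | C=C(O[Si](C)(C)C)C(C)=C(OC)O[Si](C)(C)C
F10 | step 3 | 4-chloro-3-methyl-6-(propan-2-yl)-2H-pyran-2-one | CC(C)C1=CC(Cl)=C(C)C(=O)O1
A1 | alternative 1 | 1-(4,6-dihydroxy-2-methoxy-3-methylphenyl)-3-methylbutan-1-one | COc1c(C)c(O)cc(O)c1C(=O)CC(C)C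
A2 | alternative 1 | 1-(4,6-dihydroxy-2-methoxy-3-methylphenyl)-2-methylpropan-1-one | COc1c(C)c(O)cc(O)c1C(=O)C(C)C
A3 | alternative 1 | formaldehyde | C=O
A4 | alternative 1 | 1-{3-[(dimethylamino)methyl]-2,4-dihydroxy-6-methoxy-5-methylphenyl}-2-methylpropan-1-one | CN(C)Cc1c(O)c(C)c(OC)c(C(=O)C(C)C)c1O
A5 | alternative 1 | 5-hydroxy-3-methoxy-2-methyl-6-methylidene-4-(2-methylpropanoyl)cyclohexa-2,4-dien-1-one | C=C1C(=O)C(C)=C(OC)C(C(=O)C(C)C)=C1O
A6 | alternative 2 | 1-[4-methoxy-5-methyl-3-(2-methylpropanoyl)-2-oxo-2H-pyran-6-yl]-3-[4-methoxy-5-methyl-3-(3-methylbutanoyl)-2-oxo-2H-pyran-6-yl]propane | COC1=C(C(=O)C(C)C)C(=O)OC(CCCC2=C(C)C(OC)=C(C(=O)CC(C)C)C(=O)O2)=C1C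
A7 | alternative 3 | tetramethyl propane-1,1,3,3-tetracarboxylate | COC(=O)C(CC(C(=O)OC)C(=O)OC)C(=O)OC
A8 | alternative 3 | 2-methylheptane-3,5-dione | CCC(=O)CC(=O)C(C)C
A9 | alternative 3 | 7-methyloctane-3,5-dione | CCC(=O)CC(=O)CC(C)C
A10 | alternative 3 | 1-[3-({2,4,6-trihydroxy-3-methyl-5-(2-methylpropanoyl)phenyl}methyl)-2,4,6-trihydroxy-5-methylphenyl]-3-methylbutan-1-one | CC(C)CC(=O)c1c(O)c(C)c(O)c(Cc2c(O)c(C)c(O)c(C(=O)C(C)C)c2O)c1O
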